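Irisoquin's ring is numbered C1(=O), C2(OH), C3(octadecyl), C4(=O), C5(OMe), C6(H). The hydroxyquinone ring is a masked cyclohex-5-ene-1,2,4-trione in which C2 sits at the carboxyl level beside C1 and C3 is the enolisable α-carbon of the C4 ketone. It is therefore cut into C3–C4 plus chain (eicosanoyl chloride), the enol ether C5(OMe)=C6 (methyl vinyl ether) and the oxalyl unit C1–C2 (methyl chlorooxoacetate). In the key step, a one-flask [4+2] annulation, the acid chloride acylates the enol ether terminus C6 of a 2-methoxy-3-silyloxy-1,3-diene; fluoride then frees the C3 enolate, whose Dieckmann-type attack on the ester carbon C2 closes the ring and gives irisoquin directly.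

Key step: step 3

Remark: the ring closure first gives the 1,2,4-trione tautomer, which enolises at once to the 2-hydroxy-1,4-quinone drawn for irisoquin; the ring numbering above is used for all intermediates.

Step 1
Reactants: 1 eicosanoyl chloride; 2 methyl vinyl ether (excess)
Product: 5 2-methoxydocos-1-en-3-one, via 1-methoxyvinyllithium 3 (not isolated), via chloro(1-methoxyvinyl)zinc 4 (not isolated)
Conditions: t-BuLi, THF, −78 → 0 °C; ZnCl2, 0 °C; then 1, Pd(PPh3)4 (cat.), 0 °C → rt; NaHCO3 work-up
Reagents that add atoms: none
Why: α-Lithiation of the enol ether, transmetalation to zinc and Pd-catalysed coupling of the alkenylzinc with the acid chloride (Negishi acylation) should stop at the ketone, because the organozinc does not add to the α-methoxy enone that is formed.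

Step 2
Reactants: 5 2-methoxydocos-1-en-3-one
Product: 6 (3Z)-3-(tert-butyldimethylsilyloxy)-2-methoxydocosa-1,3-diene
Conditions: LiN(SiMe3)2, THF, −78 °C; TBSOTf, −78 → 0 °C; non-aqueous work-up, used crude
Reagents that add atoms: tert-butyldimethylsilyl trifluoromethanesulfonate (TBSOTf), CC(C)(C)[Si](C)(C)OS(=O)(=O)C(F)(F)F
Why: LiN(SiMe3)2 removes a proton from the CH2 next to the carbonyl (ring C3), the only enolisable position, and O-silylation of the lithium enolate (silyl enol ether formation) should give the 2,3-dioxygenated diene, mainly as the (3Z) isomer, whose geometry has no bearing on the ring closure.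

Step 3
Reactants: 6 (3Z)-3-(tert-butyldimethylsilyloxy)-2-methoxydocosa-1,3-diene; 7 methyl chlorooxoacetate
Product: 10 irisoquin, via silyl dienoate 8 (not isolated), via ammonium enolate 9 (not isolated)
Conditions: pyridine, CH2Cl2, −20 °C → rt; then Bu4NF, THF, 0 °C → rt; 1 M HCl work-up
Reagents that add atoms: none
Why: The acylpyridinium salt formed from 7 should be attacked by C6, the unsubstituted terminus of the methyl enol ether, and loss of the C6 proton to pyridine gives the push-pull dienoate 8; this is the known C-acylation of enol ethers by oxalyl-type acid chlorides. Fluoride then cleaves the Si–O bond, and the enolate carbon C3 of 9 adds to the ester carbonyl C2 and expels methoxide, an intramolecular Claisen (Dieckmann-type) condensation of the kind that closes 2,5-dihydroxyquinones from α-keto esters. The ring closes in the 6-(enolendo)-exo-trig mode, whereas aldol attack of C3 on the C1 ketone would be a disfavoured and reversible 5-(enolendo)-exo-trig closure, and the Claisen product is drained as its stabilised hydroxyquinone anion. No stereocentre is formed, and the C5=C6 geometry needed for closure (C1 cis to C4) is reached by easy rotation about the push-pull double bond. The step needs site selectivity in the first acylation, secured because the hindered trisubstituted silyl enol ether terminus C3 does not react with acid chlorides without a Lewis acid. The placing of OH against OMe is fixed because the methoxy group enters on C5 with methyl vinyl ether and C2 arrives at the ester oxidation level.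

Compound list
1 | eicosanoyl chloride (arachidoyl chloride) | CCCCCCCCCCCCCCCCCCCC(=O)Cl | starting material
2 | methyl vinyl ether (methoxyethene) | COC=C | starting material
3 | 1-methoxyvinyllithium | [Li]C(=C)OC | intermediate
4 | chloro(1-methoxyvinyl)zinc | COC(=C)[Zn]Cl | intermediate
5 | 2-methoxydocos-1-en-3-one | C=C(OC)C(=O)CCCCCCCCCCCCCCCCCCC | intermediate
6 | (3Z)-3-(tert-butyldimethylsilyloxy)-2-methoxydocosa-1,3-diene | C=C(OC)/C(O[Si](C)(C)C(C)(C)C)=C/CCCCCCCCCCCCCCCCCC | intermediate
7 | methyl chlorooxoacetate (methyl oxalyl chloride) | COC(=O)C(=O)Cl | starting material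
8 | methyl (3E,5Z)-5-(tert-butyldimethylsilyloxy)-4-methoxy-2-oxotetracosa-3,5-dienoate | COC(=O)C(=O)/C=C(OC)\C(O[Si](C)(C)C(C)(C)C)=C\CCCCCCCCCCCCCCCCCC | intermediate
9 | tetrabutylammonium enolate (C5–C6 enolate) of methyl (3E)-4-methoxy-2,5-dioxotetracos-3-enoate | CCCC[N+](CCCC)(CCCC)CCCC.COC(=O)C(=O)/C=C(OC)\C([O-])=C\CCCCCCCCCCCCCCCCCC | intermediate
10 | irisoquin (2-hydroxy-5-methoxy-3-octadecyl-1,4-benzoquinone) | CCCCCCCCCCCCCCCCCCC1=C(O)C(=O)C=C(OC)C1=O | target

Total step count: 3
Longest linear sequence: 3 steps (1 and 2 → 5 → 6 → 10; 7 enters in step 3)

Steps most likely to fail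

Step 3. The first acylation may stray to the silyl enol ether terminus or to oxygen, the dienoate may be consumed by cycloaddition with unreacted diene, and the freed enolate may close on oxygen instead of carbon. The fallback uses known double Claisen chemistry, sets out from 5 and comes back at 10. Dilute HCl in THF hydrolyses the enol ether of 5 to docosane-2,3-dione F1. F1 is added slowly to excess dimethyl oxalate and NaOMe in THF/MeOH. The methyl group (C6) should be acylated first, giving methyl 2,4,5-trioxotetracosanoate F2 as its enolate. The C3 enolate then closes the ring on the remaining ester carbon, again forming the C2–C3 bond, and acidification gives 2,5-dihydroxy-3-octadecyl-1,4-benzoquinone F3. F3 is mono-methylated in MeOH with catalytic H2SO4; acid-catalysed etherification should take place only at the hydroxyl on the carbon next to the unsubstituted C6, the one next to the octadecyl group being shielded, to give 10.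

Step 2. The doubly activated silyl dienol ether may be lost by protodesilylation or hydrolysis during isolation and handling. The fallback sets out from 5 and comes back at 10. The lithium enolate of 5 is trapped with acetic anhydride to give the robust, chromatographable enol ester (3Z)-2-methoxydocosa-1,3-dien-3-yl acetate F4. Its enol ether terminus is acylated with 7 and pyridine to methyl (3E,5Z)-5-acetoxy-4-methoxy-2-oxotetracosa-3,5-dienoate F5. NaOMe in MeOH/THF then removes the acetyl group as methyl acetate and gives the sodium enolate of methyl (3E)-4-methoxy-2,5-dioxotetracos-3-enoate F6, which should undergo the same Claisen closure to 10.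

Step 1. Incomplete transmetalation may lead to double addition of the organolithium, and the acyl–Pd(PPh3)2Cl intermediate may decarbonylate. The fallback sets out from 1 and comes back at 5. Compound 1 is converted with N,O-dimethylhydroxylamine hydrochloride and pyridine into N-methoxy-N-methyleicosanamide F7. 1-Methoxyvinyllithium 3 is then added in THF at −78 → 0 °C; the chelated tetrahedral adduct stops at the ketone stage and should give 5 on neutral work-up.

Further compounds
F1 | step 3 | docosane-2,3-dione | CC(=O)C(=O)CCCCCCCCCCCCCCCCCCC
F2 | step 3 | methyl 2,4,5-trioxotetracosanoate | COC(=O)C(=O)CC(=O)C(=O)CCCCCCCCCCCCCCCCCCC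
F3 | step 3 | 2,5-dihydroxy-3-octadecyl-1,4-benzoquinone | CCCCCCCCCCCCCCCCCCC1=C(O)C(=O)C=C(O)C1=O
F4 | step 2 | (3Z)-2-methoxydocosa-1,3-dien-3-yl acetate | C=C(OC)/C(OC(C)=O)=C/CCCCCCCCCCCCCCCCCC
F5 | step 2 | methyl (3E,5Z)-5-acetoxy-4-methoxy-2-oxotetracosa-3,5-dienoate | COC(=O)C(=O)/C=C(OC)\C(OC(C)=O)=C\CCCCCCCCCCCCCCCCCC
F6 | step 2 | sodium enolate (C5–C6 enolate) of methyl (3E)-4-methoxy-2,5-dioxotetracos-3-enoate | [Na+].COC(=O)C(=O)/C=C(OC)\C([O-])=C\CCCCCCCCCCCCCCCCCC
F7 | step 1 | N-methoxy-N-methyleicosanamide | CON(C)C(=O)CCCCCCCCCCCCCCCCCCC
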